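## Structural features

The target is a labdane in which a trans-fused decalin (rings A and B) carries two spiro junctions in a row: C9 is shared by ring B and the oxolane ring C, and C13 is shared by ring C and the γ-lactone ring D (C13–C14–C15(=O)–O–C16). Five of the six stereocentres are contiguous around ring B (C5, C10, C9, C8, C7), with C9 and C10 both fully substituted and adjacent; the sixth, C13, is insulated from them by the ether oxygen and by C11–C12. The configuration is 5S,7R,8R,9R,10S,13R, that is 5α-H, 10β-CH3, 9α-O (C11 β), 8α-CH3 and 7β-OH. The two ring B substituents that must be added to an unsaturated precursor therefore enter on opposite faces: the C1 chain at C10 syn to the ether oxygen, the hydrogen at C8 anti to it. Fragile elements are the α-ketol (C6=O/C7–OH, epimerisable and oxidisable), the β-alkoxy lactone (ring C oxygen β to C15=O, open to retro-oxa-Michael cleavage by strong base) and the tertiary C9–O ether, which is a γ-alkoxy enone, and thus a leaving group under single-electron reduction or strong acid, whenever C7=C8 is unsaturated. The real difficulty is the vicinal fully substituted pair C9/C10, the face-opposed additions at C8 and C10, and the remote C13 centre. The key step uses the fact that ring B is a masked phenol: the C6 carbonyl is para to C9, and C8 and C10 carry the methyl groups C17 and C20, which is the pattern of a 4-alkyl-3,5-dimethylphenol whose side chain places the C13 hydroxyl two carbons from the ring.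

## Logic of the disconnections

**C7–O and the C7 configuration (24 ⇒ 23 ⇒ 20 ⇒ 19).** The O–C7 bond is cut last because the α-ketol is the most fragile function and the C6 ketone of 19 offers enol chemistry. This removes one stereocentre and one sensitive group. The forward steps must enolise 19 toward C7 only (20), deliver oxygen (23) and then let C7 settle in its equatorial 7β arrangement (24).

**C4–C5, ring A (19 ⇒ 18).** C4 is a tertiary cation equivalent and C5 an enol carbon, so this bond is cut. Ring A and the C5 stereocentre disappear, leaving a single carbocycle with a trisubstituted alkene on C10. The forward step needs an acid that protonates the alkene without ionising the C9 ether; C5 is α to the ketone and is set by equilibration to the trans fusion.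

**C8–H (18 ⇒ 16).** The methyl-bearing C8 is most simply the β-carbon of an enone, so the C8–H bond is removed. This restores the second enone arm of ring B. The hydrogen must arrive anti to the ether oxygen, and no carbanion may develop at C8, because it would expel the C9 alkoxide. Dissolving-metal and SmI2-type reductions are therefore excluded, and a copper hydride under ligand control is used while ring B is still flexible.

**C1–C10 (16 ⇒ 13 + 14).** C10 is the β-carbon of the other enone arm. Cutting C1–C10 returns the locally symmetric 13 and a four-carbon-plus-gem-dimethyl Grignard unit from 14. The forward step is a desymmetrising conjugate addition that creates a quaternary carbon next to the spiro carbon, syn to the ether oxygen, on one arm only; it fixes C10 and C9 together.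

**O–C9, ring C (13 ⇒ 12).** Cutting the ether bond at the spiro carbon turns ring B into an arene and removes the fully substituted C9 without any organometallic addition. The forward step is an oxidative dearomatisation in which the C13 hydroxyl must attack the para carbon faster than any external nucleophile.

**C9–C11 and ring D (12 ⇒ 11 ⇒ 2 + 7).** The aryl–C11 bond is cut to an aryl Grignard (from 2) and the C11 aldehyde 7; the C11 oxygen and the benzyl group are added back (11). Ring D is traced to the dioxolanone of 7, whose ring carbonyl (C16) is the only reducible acyl group while C15 is a carboxylate. The forward sequence needs aldehyde-selective addition, hydride selectivity for C16, and hydrogenolysis of both benzylic C–O bonds.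

**C12–C13 and C11 (7 ⇒ 6 ⇒ 4 + 5 ⇒ 3).** C11 is unmasked from a terminal alkene, and the C12–C13 bond is cut to the enolate of 4 and 5. C13 then comes from the chiral pool: in 4 the acetal centre relays the configuration of 3, so alkylation trans to tert-butyl replaces H with retention. Allyl, like H, is the lowest-priority substituent, so the (R) descriptor of 3 persists through 12 and 13 to 24.

**O–benzyl (2 ⇒ 1).** The phenol is masked so that the aryl Grignard reagent can be formed.

## Other disconnections considered

**Alternative 1:** The cut is C1–C10 plus C4–C5, a [4+2] between 2,6-dimethyl-1,4-benzoquinone A1 and 4-methyl-2-(triisopropylsilyloxy)penta-1,3-diene A2. The B-(o-tolyl)oxazaborolidine of diphenylprolinol, activated by HN(SO2CF3)2, would bind the less hindered C6 carbonyl of A1; the diene terminus C1 bonds to C10 and C4 to C5, giving the cis-fused enedione A3.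
- In its favour: ring A, the quaternary C10 (with the correct sense in A3) and C5 arise in one catalytic enantioselective step from achiral materials, and the C6 oxygen and the C7=C8 arm are already present. On C10 it is the better plan, since the chosen route must build C10 next to an existing spiro centre.
- Against it: the C4 terminus of A2 carries a cis methyl group, which disfavours the s-cis conformer and crowds the C4–C5 bond; the C2 enol silane is an extra oxygen that costs two or three steps to remove; C5 must be epimerised (equal to the chosen plan, which also relies on equilibration at C5).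
- The decisive point: C9 arrives as a ketone flanked by C10 and C8. The C11 chain would have to add from the β face, syn to the angular methyl, to give 9α-O, and C13 would have to be created without a chiral-pool source.
- Comparison: the chosen plan forms C9–O on a flat arene with no facial issue and imports C13 ready-made, so it should be shorter after the ring-forming event.

**Alternative 2:** The cut is C11–C12 plus O–C9. Mn(OAc)3 and KOAc in hot acetic acid would generate the carboxymethyl radical, which adds to C11 of the 9-methylene decalin A4; the oxidised C9 centre is captured by the carboxylate to give the spirolactone A5.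
- In its favour: the C9–O bond is set under substrate control (capture anti to C20), the reagents are cheap, and C8 and C10 already exist in A4. The C8 face problem of the chosen plan does not arise, and on that point this alternative is the better one.
- Against it: A4 itself needs an enantioselective decalin synthesis and methylenation of a hindered C9 ketone; trivalent manganese in hot acid next to a neopentyl-type tertiary centre invites Wagner–Meerwein migration of C20 and attack on the Δ5 alkene.
- The decisive point: A5 has C13 as a carbonyl, so ring D and the C13 stereocentre must still be built by two C–C bond formations with no nearby controlling element. Here the chosen plan, with C13 from malic acid, is clearly better.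
- Comparison: the C6/C7 oxygens would also have to be introduced from the Δ5 alkene, so the step count should exceed that of the chosen plan.

**Alternative 3:** The cut is C15–O/O–C16. A Baeyer–Villiger monooxygenase of the cyclohexanone-monooxygenase type (NADPH recycling, O2) would insert oxygen next to C15 of the spiro-cyclobutanone A6, giving the Δ5 spiro-lactone A7 and creating C13.
- In its favour: ring D and C13 are made in the last skeletal step under catalyst control and mild aqueous conditions; cyclobutanones are privileged substrates; the lactone never has to survive organometallic steps. On that last point it is better than the chosen plan, where the lactone must pass a Grignard addition.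
- Against it: the two CH2 groups of A6 differ only through the remote chirality of the decalin, so an enzyme must accept a bulky lipophilic tetracycle and still discriminate, which calls for screening. A6 also needs a separate construction of the C8–C9–C10 array and of the four-membered ring.
- Comparison: A7 lacks both ring B oxygens, so three or four more steps are needed to reach the 6-oxo-7β-hydroxy pattern. The Rubottom and epimerisation end-game would be common to both plans (equal). Overall the chosen plan is shorter and rests on a chiral-pool centre.

Key step: step 7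

Assumptions: labdane numbering is kept for all intermediates. In steps 8 and 9 the antipode of the chiral ligand is the one that gives the stated sense of attack; both antipodes of each ligand are available. The (13R) descriptor is the same in 12, 13 and 24.

## Route

Step 1
Reactants: 1 4-bromo-3,5-dimethylphenol
Product: 2 5-(benzyloxy)-2-bromo-1,3-dimethylbenzene
Conditions: BnBr, K2CO3, DMF, rt
Reagents that add atoms: benzyl bromide, BrCc1ccccc1
Why: Williamson ether synthesis on the phenoxide; benzyl survives the Grignard and hydride steps and is removed in the same hydrogenolysis that later takes out the benzylic hydroxyl.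

Step 2
Reactants: 3 (R)-malic acid
Product: 4 2-[(2R,4R)-2-tert-butyl-5-oxo-1,3-dioxolan-4-yl]acetic acid
Conditions: tBuCHO, p-TsOH·H2O (cat.), H2SO4 (cat.), pentane, reflux, Dean–Stark
Reagents that add atoms: pivalaldehyde, CC(C)(C)C=O
Why: Acid-catalysed acetalisation takes up the α-hydroxy acid as the five-membered dioxolanone and leaves the β-carboxyl free; the cis acetal (tert-butyl syn to CH2CO2H) is the thermodynamic isomer, so the new acetal centre (2R) stores the configuration of C13 (self-regeneration of a stereocentre).

Step 3
Reactants: 4 2-[(2R,4R)-2-tert-butyl-5-oxo-1,3-dioxolan-4-yl]acetic acid; 5 allyl bromide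
Product: 6 2-[(2R,4R)-2-tert-butyl-5-oxo-4-(prop-2-en-1-yl)-1,3-dioxolan-4-yl]acetic acid
Conditions: LiN(SiMe3)2 (2.1 equiv), THF, −78 °C; 5, −78 → −30 °C; 1 M HCl
Reagents that add atoms: none
Why: Enolate alkylation of the carboxylate–enolate dianion (the carboxylate keeps C14 from being deprotonated); allyl bromide enters trans to tert-butyl, where H stood, so C13 is quaternised with net retention and has the (R) sense of the target.

Step 4
Reactants: 6 2-[(2R,4R)-2-tert-butyl-5-oxo-4-(prop-2-en-1-yl)-1,3-dioxolan-4-yl]acetic acid
Product: 7 2-[(2R,4R)-2-tert-butyl-5-oxo-4-(2-oxoethyl)-1,3-dioxolan-4-yl]acetic acid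
Conditions: O3, CH2Cl2, −78 °C; PPh3, −78 °C → rt
Reagents that add atoms: ozone, [O-][O+]=O
Why: Ozonolysis with reductive work-up cuts the terminal alkene to the C11 aldehyde; no electron-rich arene is present yet, and the acetal and the acid are inert to ozone (7 may rest as its cyclic pseudo-acid, which reopens on deprotonation).

Step 5
Reactants: 2 5-(benzyloxy)-2-bromo-1,3-dimethylbenzene; 7 2-[(2R,4R)-2-tert-butyl-5-oxo-4-(2-oxoethyl)-1,3-dioxolan-4-yl]acetic acid
Product: 11 (4R)-4-{2-[4-(benzyloxy)-2,6-dimethylphenyl]-2-hydroxyethyl}-4-hydroxyoxolan-2-one (C11 epimers), via arylmagnesium bromide 8 (not isolated), via dioxolanone carbinol 9 (not isolated), via triol acid 10 (not isolated)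
Conditions: 2, Mg (I2 cat.), THF, 60 °C; add to 7 (8: 2.3 equiv), THF, −78 → −30 °C; LiBH4 (3 equiv), −30 °C → rt; 1 M HCl to pH 3, 0 °C → rt
Reagents that add atoms: none
Why: Grignard 1,2-addition: the first equivalent makes the carboxylate and the second adds to the aldehyde far faster than to the neopentyl-type dioxolanone carbonyl, forming C9–C11; LiBH4 then reduces only the acylal-type ring carbonyl (a carboxylate is inert), releasing C16H2OH and pivalaldehyde (reduced to neopentyl alcohol), and acidification closes the γ-lactone from C16–OH onto C15. C13 is untouched and the C11 carbinol centre is removed in step 6.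

Step 6
Reactants: 11 (4R)-4-{2-[4-(benzyloxy)-2,6-dimethylphenyl]-2-hydroxyethyl}-4-hydroxyoxolan-2-one
Product: 12 (4R)-4-hydroxy-4-[2-(4-hydroxy-2,6-dimethylphenyl)ethyl]oxolan-2-one
Conditions: H2 (1 atm), 10% Pd/C, EtOAc–AcOH, rt
Reagents that add atoms: none
Why: Catalytic hydrogenolysis removes the O-benzyl group and then the para-hydroxybenzylic C11–O bond, which ionises easily toward a quinone-methide-like species in AcOH and is reduced to CH2; the lactone and the tertiary alcohol are inert, and any C11-linked lactone or cyclic-ether isomer of 11 converges on 12.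

Step 7
Reactants: 12 (4R)-4-hydroxy-4-[2-(4-hydroxy-2,6-dimethylphenyl)ethyl]oxolan-2-one
Product: 13 (13R)-dispiro dienone: 3,5-dimethylcyclohexa-2,5-dien-1-one whose C4 (= C9) is the spiro carbon of oxolane ring C, itself spiro-fused at C13 to the γ-lactone ring D
Conditions: PhI(OAc)2 (1.1 equiv), (CF3)2CHOH, 0 °C, dilute; NaHCO3
Reagents that add atoms: none
Why: Ligand exchange places the phenol oxygen of 12 on trivalent iodine, and loss of PhI and acetate in the ionising solvent leaves a phenoxonium-type cation whose positive character is greatest at the para carbon C9. The tethered tertiary C13 hydroxyl adds there, forming O–C9 and releasing the C6 carbonyl as a cross-conjugated dienone. Ring C closes in a 5-exo-trig mode and is the only ring formed. The closest known reaction type is the PhI(OAc)2- or PhI(OCOCF3)2-mediated dearomatising spiro-etherification of 4-(3-hydroxyalkyl)phenols to 1-oxaspiro[4.5]deca-6,9-dien-8-ones. No stereocentre is created: C9 carries two identical enone arms and stays prostereogenic, and C13 keeps its configuration because its C–O bond is never broken. The step needs para spiro attack to beat intermolecular capture at C9 or at the free ortho carbons C5 and C7; the five-membered transition state of the two-carbon tether, dilution and the weakly nucleophilic (CF3)2CHOH secure this. It also needs chemoselectivity for the phenol, which the substrate provides because the lactone and the tertiary alcohol offer nothing that trivalent iodine oxidises at 0 °C. The methyl groups on C8 and C10 slow the closure sterically but cannot redirect it, since the only internal nucleophile is held by the tether.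

Step 8
Reactants: 13 (13R)-dispiro dienone; 14 5-bromo-2-methylpent-2-ene
Product: 16 (13R)-9α,13-epoxy-6-oxo-4,5-secolabda-3,7-dien-15,16-olide (10β-CH3), via 4-methylpent-3-enylmagnesium bromide 15 (not isolated)
Conditions: 14, Mg, Et2O; 13, Cu(OTf)2 (5 mol %), chiral 4,5-diphenylimidazolinium chloride (carbene precursor, 7 mol %), Et2O–CH2Cl2, −40 °C, 15 (1.3 equiv) added over 2 h; aq NH4Cl
Reagents that add atoms: none
Why: Copper-catalysed asymmetric conjugate addition of a Grignard reagent to a β-methyl enone arm, forming a quaternary centre (C1–C10); the nucleophile enters syn to the small ether oxygen and anti to C11H2, which the flat dienone already favours, and the chiral carbene ligand selects which of the two diastereotopic arms becomes C10, so 10β-CH3 and 9α-O are fixed together. The magnesium dienolate is protonated at C5, and slow addition at low temperature keeps the lactone from the Grignard reagent.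

Step 9
Reactants: 16 (13R)-9α,13-epoxy-6-oxo-4,5-secolabda-3,7-dien-15,16-olide
Product: 18 (13R)-9α,13-epoxy-6-oxo-4,5-secolabd-3-en-15,16-olide (8α-CH3), via silyl enol ether 17 (not isolated)
Conditions: Cu(OAc)2·H2O (5 mol %), DTBM-SEGPHOS (5 mol %), (EtO)2MeSiH (2 equiv), toluene, 0 °C → rt; then 1 M HCl, THF, 0 °C
Reagents that add atoms: none
Why: Copper-hydride-catalysed asymmetric conjugate reduction (1,4-hydrosilylation): hydride goes to C8 while copper takes C7/O, so no carbanion ever sits next to the C9–O bond, whereas a single-electron reductant would expel that γ-alkoxide. Ring B is still conformationally free, its own facial bias is weak, and the ligand antipode is chosen to deliver hydride anti to the ether oxygen, giving 8β-H/8α-CH3; the lactone and the trisubstituted alkene are inert, and mild hydrolysis of 17 gives the ketone.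

Step 10
Reactants: 18 (13R)-9α,13-epoxy-6-oxo-4,5-secolabd-3-en-15,16-olide
Product: 19 (13R)-9α,13-epoxy-6-oxolabdan-15,16-olide (5α-H, 8α-CH3, 10β-CH3)
Conditions: MeSO3H (5 equiv), CH2Cl2, −20 → 0 °C; aq NaHCO3
Reagents that add atoms: none
Why: Proton-initiated cation–olefin cyclisation terminated by the ketone enol: Markovnikov protonation gives the tertiary C4 cation, and the C5 enol carbon closes the six-membered ring A (C4–C5), while the C7 enol cannot reach. C5 is α to the ketone and equilibrates under the acid to the trans-fused 5α-H isomer; with C7–C8 saturated the spiro ether is an ordinary tertiary cyclic ether and no longer a γ-alkoxy enone.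

Step 11
Reactants: 19 (13R)-9α,13-epoxy-6-oxolabdan-15,16-olide
Product: 20 (13R)-9α,13-epoxy-6-(trimethylsilyloxy)labd-6-en-15,16-olide
Conditions: TMSOTf (1.3 equiv), Et3N (2 equiv), CH2Cl2, 0 °C
Reagents that add atoms: trimethylsilyl trifluoromethanesulfonate, C[Si](C)(C)OS(=O)(=O)C(F)(F)F
Why: Soft enolisation gives the Δ6 silyl enol ether, because the Δ5 alternative would press the silyloxy group against the C4 gem-dimethyl group (allylic strain) and needs removal of the hindered ring-fusion hydrogen; the lactone is not silylated at 0 °C.

Step 12
Reactants: 20 (13R)-9α,13-epoxy-6-(trimethylsilyloxy)labd-6-en-15,16-olide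
Product: 23 (13R)-9α,13-epoxy-7α-hydroxy-6-oxolabdan-15,16-olide, via silyloxy epoxide 21 (not isolated), via 7α-silyloxy ketone 22 (not isolated)
Conditions: mCPBA (1.1 equiv), NaHCO3, CH2Cl2, −20 °C; then Et3N·3HF, THF, rt
Reagents that add atoms: 3-chloroperoxybenzoic acid, OOC(=O)c1cccc(Cl)c1
Why: Rubottom oxidation: epoxidation of the enol silane, ring opening with 1,4-silyl shift to the α-silyloxy ketone, then fluoride desilylation. The peracid should approach anti to the syn-axial 4β- and 10β-methyl groups that flank C6, giving the axial 7α-oxygen; any β-face product is already 24, and both converge in step 13.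

Step 13
Reactants: 23 (13R)-9α,13-epoxy-7α-hydroxy-6-oxolabdan-15,16-olide
Product: 24 (5S,7R,8R,9R,10S,13R)-9,13-epoxy-7-hydroxy-6-oxolabdan-15,16-olide (7β-OH, 8α-CH3, 9α-O), the target
Conditions: DBU (0.2 equiv), CH2Cl2, rt, argon
Reagents that add atoms: none
Why: Base-mediated epimerisation of the α-ketol through the enol toward C7: the equatorial 7β-OH (trans-diequatorial to 8α-CH3 and free of the 1,3-diaxial contact with the 9α-oxygen) is the thermodynamic epimer. The 6-oxo-7-hydroxy arrangement is preferred over the transposed ketol because an sp3 C6–O would clash with the C4 and C10 methyl groups; catalytic base at rt spares the β-alkoxy lactone, and C5 stays trans.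

## Compound list

1 | 4-bromo-3,5-dimethylphenol | Cc1cc(O)cc(C)c1Br | starting material
2 | 5-(benzyloxy)-2-bromo-1,3-dimethylbenzene | Cc1cc(OCc2ccccc2)cc(C)c1Br | intermediate
3 | (R)-malic acid | O[C@H](CC(=O)O)C(=O)O | starting material
4 | 2-[(2R,4R)-2-tert-butyl-5-oxo-1,3-dioxolan-4-yl]acetic acid | OC(=O)C[C@H]1O[C@@H](C(C)(C)C)OC1=O | intermediate
5 | allyl bromide | C=CCBr | starting material
6 | 2-[(2R,4R)-2-tert-butyl-5-oxo-4-(prop-2-en-1-yl)-1,3-dioxolan-4-yl]acetic acid | OC(=O)C[C@@]1(CC=C)O[C@@H](C(C)(C)C)OC1=O | intermediate
7 | 2-[(2R,4R)-2-tert-butyl-5-oxo-4-(2-oxoethyl)-1,3-dioxolan-4-yl]acetic acid | OC(=O)C[C@@]1(CC=O)O[C@@H](C(C)(C)C)OC1=O | intermediate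
8 | [4-(benzyloxy)-2,6-dimethylphenyl]magnesium bromide | Cc1cc(OCc2ccccc2)cc(C)c1[Mg]Br | intermediate (not isolated)
9 | 2-[(2R,4R)-4-{2-[4-(benzyloxy)-2,6-dimethylphenyl]-2-hydroxyethyl}-2-tert-butyl-5-oxo-1,3-dioxolan-4-yl]acetic acid, carbinol epimers, present as its magnesium salt | OC(=O)C[C@@]1(CC(O)c2c(C)cc(OCc3ccccc3)cc2C)O[C@@H](C(C)(C)C)OC1=O | intermediate (not isolated)
10 | (3R)-5-[4-(benzyloxy)-2,6-dimethylphenyl]-3,5-dihydroxy-3-(hydroxymethyl)pentanoic acid, C5 epimers | OC(=O)C[C@@](O)(CO)CC(O)c1c(C)cc(OCc2ccccc2)cc1C | intermediate (not isolated)
11 | (4R)-4-{2-[4-(benzyloxy)-2,6-dimethylphenyl]-2-hydroxyethyl}-4-hydroxyoxolan-2-one, carbinol epimers | Cc1cc(OCc2ccccc2)cc(C)c1C(O)C[C@]1(O)COC(=O)C1 | intermediate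
12 | (4R)-4-hydroxy-4-[2-(4-hydroxy-2,6-dimethylphenyl)ethyl]oxolan-2-one (key-step precursor) | Cc1cc(O)cc(C)c1CC[C@]1(O)COC(=O)C1 | intermediate
13 | (13R)-dispiro dienone with rings B, C and D: 3,5-dimethylcyclohexa-2,5-dienone spiro at C9 to the oxolane, which is spiro at C13 to the γ-lactone (key-step product) | CC1=CC(=O)C=C(C)C12CC[C@@]1(COC(=O)C1)O2 | intermediate
14 | 5-bromo-2-methylpent-2-ene | CC(C)=CCCBr | starting material
15 | (4-methylpent-3-en-1-yl)magnesium bromide | CC(C)=CCC[Mg]Br | intermediate (not isolated)
16 | (13R)-9α,13-epoxy-6-oxo-4,5-secolabda-3,7-dien-15,16-olide (10β-CH3, C1 chain syn to the ether oxygen) | CC1=CC(=O)C[C@](C)(CCC=C(C)C)[C@@]12CC[C@@]1(COC(=O)C1)O2 | intermediate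
17 | (13R)-6-[diethoxy(methyl)silyloxy]-9α,13-epoxy-4,5-secolabda-3,6-dien-15,16-olide (8α-CH3) | C[C@@H]1C=C(O[Si](C)(OCC)OCC)C[C@](C)(CCC=C(C)C)[C@@]12CC[C@@]1(COC(=O)C1)O2 | intermediate (not isolated)
18 | (13R)-9α,13-epoxy-6-oxo-4,5-secolabd-3-en-15,16-olide (8α-CH3, 8β-H) | C[C@@H]1CC(=O)C[C@](C)(CCC=C(C)C)[C@@]12CC[C@@]1(COC(=O)C1)O2 | intermediate
19 | (13R)-9α,13-epoxy-6-oxolabdan-15,16-olide (5α-H, 8α-CH3, 10β-CH3) | C[C@@H]1CC(=O)[C@H]2C(C)(C)CCC[C@]2(C)[C@@]12CC[C@@]1(COC(=O)C1)O2 | intermediate
20 | (13R)-9α,13-epoxy-6-(trimethylsilyloxy)labd-6-en-15,16-olide | C[C@@H]1C=C(O[Si](C)(C)C)[C@H]2C(C)(C)CCC[C@]2(C)[C@@]12CC[C@@]1(COC(=O)C1)O2 | intermediate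
21 | (13R)-6α,7α:9α,13-diepoxy-6β-(trimethylsilyloxy)labdan-15,16-olide | C[C@@H]1[C@@H]3O[C@]3(O[Si](C)(C)C)[C@H]2C(C)(C)CCC[C@]2(C)[C@@]12CC[C@@]1(COC(=O)C1)O2 | intermediate (not isolated)
22 | (13R)-9α,13-epoxy-6-oxo-7α-(trimethylsilyloxy)labdan-15,16-olide | C[C@@H]1[C@H](O[Si](C)(C)C)C(=O)[C@H]2C(C)(C)CCC[C@]2(C)[C@@]12CC[C@@]1(COC(=O)C1)O2 | intermediate (not isolated)
23 | (13R)-9α,13-epoxy-7α-hydroxy-6-oxolabdan-15,16-olide | C[C@@H]1[C@H](O)C(=O)[C@H]2C(C)(C)CCC[C@]2(C)[C@@]12CC[C@@]1(COC(=O)C1)O2 | intermediate
24 | (5S,7R,8R,9R,10S,13R)-9,13-epoxy-7-hydroxy-6-oxolabdan-15,16-olide | C[C@@H]1[C@@H](O)C(=O)[C@H]2C(C)(C)CCC[C@]2(C)[C@@]12CC[C@@]1(COC(=O)C1)O2 | target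

## Step count and least certain steps

Total: 13 steps. Longest linear sequence: 12 steps (3 → 4 → 6 → 7 → 11 → 12 → 13 → 16 → 18 → 19 → 20 → 23 → 24). The aryl branch (step 1) joins at step 5, and 14 enters at step 8.

**Step 7 (key step).** The hindered tertiary hydroxyl may close too slowly, so that the phenoxonium intermediate is captured intermolecularly by solvent or acetate at C9 or at the free ortho carbons, or the phenol couples oxidatively with itself. The fallback sets out from 12 and comes back at 13: anodic oxidation at constant current (carbon anode, Bu4NBF4, (CF3)2CHOH–CH2Cl2) generates the same cation at a low stationary concentration with no ligand on oxygen and no acetate present. This fallback makes no compound outside the list (entry F0).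

**Step 8.** Conjugate addition must form a quaternary carbon next to the spiro carbon. Slow addition may let the Grignard reagent attack the lactone or the C6 carbonyl, electron transfer from the cuprate may re-aromatise ring B with loss of the ether, and the ligand may distinguish the two arms poorly because they differ only through remote C13. The fallback sets out from 13 and returns at 16: the stoichiometric homocuprate made from 15 and CuBr·SMe2, with BF3·OEt2 at −78 °C, is the most forcing known conjugate-addition protocol and is achiral. It should give 16 together with the arm isomer F1 (both from attack syn to oxygen); the two are diastereomers because of C13 and are separated by chromatography.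

**Step 9.** Hydride delivery to C8 anti to the ether oxygen rests on ligand control over a hindered β-carbon; a mismatch with the substrate would lead to slow turnover or poor facial selectivity. The fallback sets out from 16 and returns at 19, replacing ligand control by hydroxyl direction. Ring A is closed first with MeSO3H (short and cold, since the substrate is then a γ-alkoxy enone) to the tetracyclic enone F2. Luche reduction (NaBH4, CeCl3·7H2O) delivers hydride from the open α face to give the 6β-allylic alcohol F3. Hydrogenation with [Ir(cod)(PCy3)(py)]PF6 under H2 adds hydrogen from the face of the hydroxyl, giving the saturated 6β-alcohol F4 with 8β-H. Dess–Martin periodinane oxidises F4 to 19.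

**Step 10.** Under MeSO3H the tertiary C9–O ether may ionise reversibly in competition with alkene protonation, which would open the way to elimination toward C8 or C11 or to epimerisation at C9; alkene isomerisation may also stall the closure. The fallback sets out from 18 and returns at 19, separating cation generation from strong Brønsted acid. Dry HCl in CH2Cl2 at −78 °C adds to the alkene to give the tertiary chloride F5. TMSOTf/Et3N converts F5 into the C5 trimethylsilyl enol ether F6 together with the C7 regioisomer F7. TiCl4 at −78 °C then effects the Lewis-acid tert-alkylation of the enol silane in F6 to give 19, while F7 cannot reach C4 and is returned to F5 on work-up.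

**Step 5.** The di-ortho-substituted aryl Grignard reagent may act as a base toward the aldehyde (enolisation at C12) or reach the dioxolanone carbonyl, and the one-pot reduction depends on clean addition. The fallback sets out from 4 (with 8 as the aryl source) and returns at 11, forming C12–C13 in place of C9–C11. Reagent 8 and 2-chloro-N-methoxy-N-methylacetamide give the chloromethyl ketone F8. The dianion of 4 (LiN(SiMe3)2, 2 equiv) is alkylated with F8 in the presence of LiI, trans to tert-butyl, to give the keto acid F9. LiBH4 reduces both the aryl ketone and the dioxolanone carbonyl of F9 to 10, which lactonises to 11 on acidification.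

## Further compounds

F0 | step 7 | none | none
F1 | step 8 | arm isomer of 16 (chain added to the other enone arm, syn to the ether oxygen; C9 and C10 inverted, 13R) | CC1=CC(=O)C[C@@](C)(CCC=C(C)C)[C@]12CC[C@@]1(COC(=O)C1)O2
F2 | step 9 | (13R)-9α,13-epoxy-6-oxolabd-7-en-15,16-olide (5α-H) | CC1=CC(=O)[C@H]2C(C)(C)CCC[C@]2(C)[C@@]12CC[C@@]1(COC(=O)C1)O2
F3 | step 9 | (13R)-9α,13-epoxy-6β-hydroxylabd-7-en-15,16-olide | CC1=C[C@@H](O)[C@H]2C(C)(C)CCC[C@]2(C)[C@@]12CC[C@@]1(COC(=O)C1)O2
F4 | step 9 | (13R)-9α,13-epoxy-6β-hydroxylabdan-15,16-olide (8α-CH3) | C[C@@H]1C[C@@H](O)[C@H]2C(C)(C)CCC[C@]2(C)[C@@]12CC[C@@]1(COC(=O)C1)O2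
F5 | step 10 | (13R)-4-chloro-9α,13-epoxy-6-oxo-4,5-secolabdan-15,16-olide (tertiary chloride) | C[C@@H]1CC(=O)C[C@](C)(CCCC(C)(C)Cl)[C@@]12CC[C@@]1(COC(=O)C1)O2
F6 | step 10 | C5 trimethylsilyl enol ether of F5 | C[C@@H]1CC(O[Si](C)(C)C)=C[C@](C)(CCCC(C)(C)Cl)[C@@]12CC[C@@]1(COC(=O)C1)O2
F7 | step 10 | C7 trimethylsilyl enol ether of F5 | C[C@@H]1C=C(O[Si](C)(C)C)C[C@](C)(CCCC(C)(C)Cl)[C@@]12CC[C@@]1(COC(=O)C1)O2
F8 | step 5 | 1-[4-(benzyloxy)-2,6-dimethylphenyl]-2-chloroethan-1-one | O=C(CCl)c1c(C)cc(OCc2ccccc2)cc1C
F9 | step 5 | 2-[(2R,4R)-4-{2-[4-(benzyloxy)-2,6-dimethylphenyl]-2-oxoethyl}-2-tert-butyl-5-oxo-1,3-dioxolan-4-yl]acetic acid | OC(=O)C[C@@]1(CC(=O)c2c(C)cc(OCc3ccccc3)cc2C)O[C@@H](C(C)(C)C)OC1=O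
A1 | alternative 1 | 2,6-dimethyl-1,4-benzoquinone | CC1=CC(=O)C=C(C)C1=O
A2 | alternative 1 | 4-methyl-2-(triisopropylsilyloxy)penta-1,3-diene | C=C(O[Si](C(C)C)(C(C)C)C(C)C)C=C(C)C
A3 | alternative 1 | cis-fused decalin enedione with C2 enol silane | CC1=CC(=O)[C@@H]2C(C)(C)C=C(O[Si](C(C)C)(C(C)C)C(C)C)C[C@]2(C)C1=O
A4 | alternative 2 | 9-methylene decalin (8α-CH3, 10β-CH3, Δ5) | C[C@@H]1CC=C2C(C)(C)CCC[C@]2(C)C1=C
A5 | alternative 2 | C9 spirolactone (ring C with C13 as carbonyl) | C[C@@H]1CC=C2C(C)(C)CCC[C@]2(C)[C@@]12CCC(=O)O2
A6 | alternative 3 | prochiral spiro-cyclobutanone on ring C (Δ5) | C[C@@H]1CC=C2C(C)(C)CCC[C@]2(C)[C@@]12CCC1(CC(=O)C1)O2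
A7 | alternative 3 | Δ5 spiro-lactone (target lacking the C6 and C7 oxygens) | C[C@@H]1CC=C2C(C)(C)CCC[C@]2(C)[C@@]12CC[C@@]1(COC(=O)C1)O2
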